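**Plan**

- Retrosynthesis (target numbered as an oct-6-en-1-one, C1 = ketone carbon): cut the two O–allyl bonds, the furan O–C bond and the C8–alkyne bond (furan from an alkynediol), C6=C7 (Wittig) and aryl–C1 (Grignard). Then rejoin C1 and C6 as the enol ether C=C of a cyclohexene and cut its C2–C3 and C4–C5 bonds as a Diels–Alder retron.
- Enabling feature: C3 is a quaternary carbon carrying CH3, CH=CH2, the arm C2H2–C1(=O) and the arm C4H2–C5H2–C6H=. With C1 bonded to C6, the atoms C1–C6 form a cyclohexene in which C3 and C4 are the α- and β-carbons of methacrolein (formyl carbon = vinyl CH) and C5–C6–C1–C2 is a 2-silyloxybuta-1,3-diene.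
- Forward: the cycloaddition closes the only carbocycle, which is temporary. Methylenation and ozonolysis of the enol ether open it to a C1 aldehyde and a C6 acid. The aryl group is added at C1, C6 is taken to the aldehyde, then Wittig to the E-enal, reduction, bromide and alkyne coupling. The furan ring is closed in the penultimate step and the phenols are freed last.
- Stereochemistry: the only stereocentre, C3 (R), is set in the cycloaddition by a chiral oxazaborolidinium catalyst and, being quaternary, cannot epimerise. The 6E alkene comes from a formyl-stabilised ylide.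

Key step: step 2

Assumption: the sense of induction is taken from the formyl C–H···O pre-transition-state model, under which the catalyst made from (R)-α,α-diphenylprolinol leaves the Si face of the α-carbon of methacrolein open. The configuration of the cycloadduct should be confirmed by correlation before scale-up; the mirror-image catalyst is equally available.

**Route**

Step 1
Reactants: 1 methyl vinyl ketone
Product: 2 2-(triisopropylsilyloxy)buta-1,3-diene
Conditions: TIPSOTf, Et3N, Et2O, 0 °C → rt
Reagents that add atoms: triisopropylsilyl trifluoromethanesulfonate, CC(C)[Si](OS(=O)(=O)C(F)(F)F)(C(C)C)C(C)C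
Why: Soft enolisation (O-silylation by the silyl triflate, deprotonation of the methyl group by Et3N) is the standard way to the cross-conjugated 2-silyloxydiene, and the bulky silyl group makes it distillable.

Step 2
Reactants: 2 2-(triisopropylsilyloxy)buta-1,3-diene; 3 methacrolein
Product: 4 (1R)-1-methyl-4-(triisopropylsilyloxy)cyclohex-3-ene-1-carbaldehyde
Conditions: (R)-3,3-diphenyl-1-(2-methylphenyl)tetrahydro-1H,3H-pyrrolo[1,2-c][1,3,2]oxazaborole (12 mol %), HNTf2 (10 mol %), CH2Cl2, −78 °C; Et3N quench
Reagents that add atoms: none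
Why: The N-protonated oxazaborolidine binds the formyl oxygen of s-trans methacrolein at boron, with the formyl C–H held against the ring oxygen, and lowers the LUMO; the diene CH2 next to the silyloxy carbon (largest HOMO coefficient) bonds first to the β-carbon and the other terminus then closes onto the α-carbon in a concerted asynchronous [4+2] cycloaddition. The closest known reaction type is the cationic-oxazaborolidine-catalysed Diels–Alder reaction of α-substituted acroleins with 2-silyloxybutadienes. The cyclohexene ring is closed by this intermolecular [4+2] addition, both σ-bonds (C2–C3 and C4–C5 in target numbering) forming suprafacially on each partner. The quaternary centre is controlled by the catalyst alone: the bicyclic oxazaborolidinium and its proximal phenyl group cover one face of the bound enal, so the diene should add to the open Si face of the α-carbon and give the R configuration; endo/exo orientation is irrelevant because no second stereocentre forms. The step needs para regioselectivity, secured by the 2-silyloxy donor matched with the β-carbon of the enal, and survival of the enol ether, secured by the bulky triisopropylsilyl group and the cold Et3N quench, because hydrolysis would give an achiral 4-oxo aldehyde.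

Step 3
Reactants: 4 (1R)-1-methyl-4-(triisopropylsilyloxy)cyclohex-3-ene-1-carbaldehyde
Product: 5 {[(4R)-4-ethenyl-4-methylcyclohex-1-en-1-yl]oxy}triisopropylsilane
Conditions: Ph3PCH3Br, KOtBu, THF, 0 °C → rt
Reagents that add atoms: methyltriphenylphosphonium bromide, C[P+](c1ccccc1)(c1ccccc1)c1ccccc1.[Br-]
Why: Wittig methylenation of a non-enolisable neopentyl aldehyde under basic, non-aqueous conditions turns the formyl carbon into the vinyl CH and leaves the silyl enol ether and the quaternary centre untouched.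

Step 4
Reactants: 5 {[(4R)-4-ethenyl-4-methylcyclohex-1-en-1-yl]oxy}triisopropylsilane
Product: 8 (4R)-4-methyl-4-(2-oxoethyl)hex-5-enoic acid, via methoxy hydroperoxide 6 (not isolated), via silyl ester aldehyde 7 (not isolated)
Conditions: O3, CH2Cl2/MeOH, Sudan Red 7B end point, −78 °C; Me2S, −78 °C → rt; then aq. HF, MeCN, 0 °C
Reagents that add atoms: ozone, [O-][O+]=O
Why: Ozonolysis should cleave the electron-rich trisubstituted silyl enol ether much faster than the monosubstituted vinyl group on the quaternary carbon (the dye marks the end point); the carbonyl oxide is trapped by methanol and reduced by Me2S, and HF cleaves the silyl ester, so C1 emerges as the aldehyde and C6 as the acid.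

Step 5
Reactants: 9 4-bromoresorcinol
Product: 10 1-bromo-2,4-bis(prop-2-en-1-yloxy)benzene
Conditions: allyl bromide, K2CO3, acetone, reflux
Reagents that add atoms: allyl bromide, C=CCBr
Why: Williamson etherification of both phenols gives allyl ethers that tolerate organomagnesium, hydride, ylide, copper and gold chemistry and can be removed at the end without acid.

Step 6
Reactants: 10 1-bromo-2,4-bis(prop-2-en-1-yloxy)benzene; 8 (4R)-4-methyl-4-(2-oxoethyl)hex-5-enoic acid
Product: 12 (4R)-4-{2-[2,4-bis(prop-2-en-1-yloxy)phenyl]-2-hydroxyethyl}-4-methylhex-5-enoic acid (carbinol epimers), via arylmagnesium bromide 11 (not isolated)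
Conditions: 10, Mg, LiCl, THF, rt; then 8 (0.43 equiv), THF, −40 → 0 °C; cold 1 M HCl to pH 4
Reagents that add atoms: none
Why: Magnesium insertion gives an aryl Grignard reagent that tolerates the ortho allyloxy group; one equivalent converts the acid into an inert magnesium carboxylate and the next adds to the aldehyde (Grignard addition), the uncontrolled carbinol centre being oxidised away in step 8.

Step 7
Reactants: 12 (4R)-4-{2-[2,4-bis(prop-2-en-1-yloxy)phenyl]-2-hydroxyethyl}-4-methylhex-5-enoic acid
Product: 13 (3R)-1-[2,4-bis(prop-2-en-1-yloxy)phenyl]-3-ethenyl-3-methylhexane-1,6-diol (C1 epimers)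
Conditions: LiAlH4, THF, 0 °C → reflux; H2O, aq. NaOH
Reagents that add atoms: none
Why: LiAlH4 reduces the carboxylic acid to the primary alcohol under basic conditions that do not ionise the electron-rich benzylic alcohol and leave the isolated alkenes and allyl ethers alone.

Step 8
Reactants: 13 (3R)-1-[2,4-bis(prop-2-en-1-yloxy)phenyl]-3-ethenyl-3-methylhexane-1,6-diol
Product: 14 (4R)-4-{2-[2,4-bis(prop-2-en-1-yloxy)phenyl]-2-oxoethyl}-4-methylhex-5-enal
Conditions: Dess–Martin periodinane (3 equiv), NaHCO3, CH2Cl2, 0 °C → rt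
Reagents that add atoms: none
Why: Buffered Dess–Martin oxidation takes the primary alcohol to the aldehyde and the benzylic alcohol to the aryl ketone in one operation, under neutral conditions that avoid aldol closure of the 1,6-dicarbonyl compound.

Step 9
Reactants: 14 (4R)-4-{2-[2,4-bis(prop-2-en-1-yloxy)phenyl]-2-oxoethyl}-4-methylhex-5-enal
Product: 15 (2E,6R)-6-{2-[2,4-bis(prop-2-en-1-yloxy)phenyl]-2-oxoethyl}-2,6-dimethylocta-2,7-dienal
Conditions: Ph3P=C(CH3)CHO, toluene, 90 °C
Reagents that add atoms: 2-(triphenylphosphoranylidene)propanal, CC(C=O)=P(c1ccccc1)(c1ccccc1)c1ccccc1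
Why: The formyl-stabilised ylide reacts only with the aldehyde, not with the deactivated aryl ketone, and reversible oxaphosphetane formation in this Wittig reaction should give the E-configured 2-methyl enal (chain trans to CHO).

Step 10
Reactants: 15 (2E,6R)-6-{2-[2,4-bis(prop-2-en-1-yloxy)phenyl]-2-oxoethyl}-2,6-dimethylocta-2,7-dienal
Product: 16 (3R,6E)-1-[2,4-bis(prop-2-en-1-yloxy)phenyl]-3-ethenyl-8-hydroxy-3,7-dimethyloct-6-en-1-one
Conditions: NaBH4 (0.5 equiv), CH2Cl2/EtOH, −78 °C
Reagents that add atoms: none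
Why: At low temperature borohydride should reduce the aldehyde by 1,2-addition far faster than the hindered 2,4-dialkoxyaryl ketone, giving the allylic alcohol with the alkene geometry unchanged.

Step 11
Reactants: 16 (3R,6E)-1-[2,4-bis(prop-2-en-1-yloxy)phenyl]-3-ethenyl-8-hydroxy-3,7-dimethyloct-6-en-1-one
Product: 17 (3R,6E)-1-[2,4-bis(prop-2-en-1-yloxy)phenyl]-8-bromo-3-ethenyl-3,7-dimethyloct-6-en-1-one
Conditions: CBr4, PPh3, CH2Cl2, −20 → 0 °C
Reagents that add atoms: carbon tetrabromide, BrC(Br)(Br)Br
Why: The Appel reaction converts the primary allylic alcohol into the bromide by SN2 displacement of the oxyphosphonium group under neutral conditions, without allylic transposition and without touching the ketone.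

Step 12
Reactants: 18 hydroxyacetone
Product: 19 2-methylbut-3-yne-1,2-diol (racemic)
Conditions: HC≡CMgBr (2.5 equiv), THF, 0 °C → rt; 1 M HCl, 0 °C
Reagents that add atoms: ethynylmagnesium bromide, C#C[Mg]Br
Why: Grignard addition of the acetylide to the ketone (after deprotonation of the hydroxyl by the first equivalent) gives the alkynediol; racemic material suffices because its carbinol centre is lost on aromatisation.

Step 13
Reactants: 17 (3R,6E)-1-[2,4-bis(prop-2-en-1-yloxy)phenyl]-8-bromo-3-ethenyl-3,7-dimethyloct-6-en-1-one; 19 2-methylbut-3-yne-1,2-diol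
Product: 20 (3R,6E)-1-[2,4-bis(prop-2-en-1-yloxy)phenyl]-3-ethenyl-11,12-dihydroxy-3,7,11-trimethyldodec-6-en-9-yn-1-one (C11 epimers)
Conditions: 19 (1.5 equiv), CuI (20 mol %), n-Bu4NI (20 mol %), K2CO3, DMF, rt
Reagents that add atoms: none
Why: The copper acetylide formed with carbonate base should displace the primary allylic bromide at the CH2 terminus, away from the trisubstituted alkene carbon (copper-catalysed alkyne–allyl halide coupling); free hydroxyl groups and the ketone are tolerated and the E alkene is kept.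

Step 14
Reactants: 20 (3R,6E)-1-[2,4-bis(prop-2-en-1-yloxy)phenyl]-3-ethenyl-11,12-dihydroxy-3,7,11-trimethyldodec-6-en-9-yn-1-one
Product: 22 (3R,6E)-1-[2,4-bis(prop-2-en-1-yloxy)phenyl]-3-ethenyl-3,7-dimethyl-8-(4-methylfuran-2-yl)oct-6-en-1-one, via hydroxydihydrofuran 21 (not isolated)
Conditions: Ph3PAuNTf2 (2 mol %), THF, rt
Reagents that add atoms: none
Why: Cationic gold activates the alkyne for 5-endo-dig attack by the primary hydroxyl and the resulting 3-hydroxy-2,3-dihydrofuran loses water to aromatise (gold-catalysed cyclodehydration of 3-alkyne-1,2-diols), which places the side chain at furan C2 and the methyl group at C4 without ambiguity.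

Step 15
Reactants: 22 (3R,6E)-1-[2,4-bis(prop-2-en-1-yloxy)phenyl]-3-ethenyl-3,7-dimethyl-8-(4-methylfuran-2-yl)oct-6-en-1-one
Product: 23 (3R,6E)-1-(2,4-dihydroxyphenyl)-3-ethenyl-3,7-dimethyl-8-(4-methylfuran-2-yl)oct-6-en-1-one (CNP0249327.1)
Conditions: Pd(PPh3)4 (5 mol %), morpholine (10 equiv), THF, rt
Reagents that add atoms: none
Why: Zerovalent palladium ionises both aryl allyl ethers to η3-allyl complexes and phenoxides and morpholine traps the allyl groups (Tsuji–Trost deallylation), a neutral deprotection that spares the acid-sensitive furan, the skipped diene and the vinyl group.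

**Compound list**

1 | methyl vinyl ketone | CC(=O)C=C | starting material
2 | 2-(triisopropylsilyloxy)buta-1,3-diene | C=CC(=C)O[Si](C(C)C)(C(C)C)C(C)C | intermediate
3 | methacrolein | C=C(C)C=O | starting material
4 | (1R)-1-methyl-4-(triisopropylsilyloxy)cyclohex-3-ene-1-carbaldehyde | O=C[C@]1(C)CCC(O[Si](C(C)C)(C(C)C)C(C)C)=CC1 | intermediate
5 | {[(4R)-4-ethenyl-4-methylcyclohex-1-en-1-yl]oxy}triisopropylsilane | C=C[C@]1(C)CCC(O[Si](C(C)C)(C(C)C)C(C)C)=CC1 | intermediate
6 | triisopropylsilyl (4R)-4-(2-hydroperoxy-2-methoxyethyl)-4-methylhex-5-enoate (hemiperacetal epimers) | C=C[C@@](C)(CC(OC)OO)CCC(=O)O[Si](C(C)C)(C(C)C)C(C)C | intermediate (not isolated)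
7 | triisopropylsilyl (4R)-4-methyl-4-(2-oxoethyl)hex-5-enoate | C=C[C@@](C)(CC=O)CCC(=O)O[Si](C(C)C)(C(C)C)C(C)C | intermediate (not isolated)
8 | (4R)-4-methyl-4-(2-oxoethyl)hex-5-enoic acid | C=C[C@@](C)(CC=O)CCC(=O)O | intermediate
9 | 4-bromoresorcinol | Oc1ccc(Br)c(O)c1 | starting material
10 | 1-bromo-2,4-bis(prop-2-en-1-yloxy)benzene | C=CCOc1ccc(Br)c(OCC=C)c1 | intermediate
11 | [2,4-bis(prop-2-en-1-yloxy)phenyl]magnesium bromide | C=CCOc1ccc([Mg]Br)c(OCC=C)c1 | intermediate (not isolated)
12 | (4R)-4-{2-[2,4-bis(prop-2-en-1-yloxy)phenyl]-2-hydroxyethyl}-4-methylhex-5-enoic acid (carbinol epimers) | C=C[C@@](C)(CC(O)c1ccc(OCC=C)cc1OCC=C)CCC(=O)O | intermediate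
13 | (3R)-1-[2,4-bis(prop-2-en-1-yloxy)phenyl]-3-ethenyl-3-methylhexane-1,6-diol (C1 epimers) | C=C[C@@](C)(CC(O)c1ccc(OCC=C)cc1OCC=C)CCCO | intermediate
14 | (4R)-4-{2-[2,4-bis(prop-2-en-1-yloxy)phenyl]-2-oxoethyl}-4-methylhex-5-enal | C=C[C@@](C)(CC(=O)c1ccc(OCC=C)cc1OCC=C)CCC=O | intermediate
15 | (2E,6R)-6-{2-[2,4-bis(prop-2-en-1-yloxy)phenyl]-2-oxoethyl}-2,6-dimethylocta-2,7-dienal | C=C[C@@](C)(CC(=O)c1ccc(OCC=C)cc1OCC=C)CC/C=C(\C)C=O | intermediate
16 | (3R,6E)-1-[2,4-bis(prop-2-en-1-yloxy)phenyl]-3-ethenyl-8-hydroxy-3,7-dimethyloct-6-en-1-one | C=C[C@@](C)(CC(=O)c1ccc(OCC=C)cc1OCC=C)CC/C=C(\C)CO | intermediate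
17 | (3R,6E)-1-[2,4-bis(prop-2-en-1-yloxy)phenyl]-8-bromo-3-ethenyl-3,7-dimethyloct-6-en-1-one | C=C[C@@](C)(CC(=O)c1ccc(OCC=C)cc1OCC=C)CC/C=C(\C)CBr | intermediate
18 | hydroxyacetone | CC(=O)CO | starting material
19 | 2-methylbut-3-yne-1,2-diol (racemic) | C#CC(C)(O)CO | intermediate
20 | (3R,6E)-1-[2,4-bis(prop-2-en-1-yloxy)phenyl]-3-ethenyl-11,12-dihydroxy-3,7,11-trimethyldodec-6-en-9-yn-1-one (C11 epimers) | C=C[C@@](C)(CC(=O)c1ccc(OCC=C)cc1OCC=C)CC/C=C(\C)CC#CC(C)(O)CO | intermediate
21 | (3R,6E)-1-[2,4-bis(prop-2-en-1-yloxy)phenyl]-3-ethenyl-8-(3-hydroxy-3-methyl-2,3-dihydrofuran-5-yl)-3,7-dimethyloct-6-en-1-one | C=C[C@@](C)(CC(=O)c1ccc(OCC=C)cc1OCC=C)CC/C=C(\C)CC1=CC(C)(O)CO1 | intermediate (not isolated)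
22 | (3R,6E)-1-[2,4-bis(prop-2-en-1-yloxy)phenyl]-3-ethenyl-3,7-dimethyl-8-(4-methylfuran-2-yl)oct-6-en-1-one | C=C[C@@](C)(CC(=O)c1ccc(OCC=C)cc1OCC=C)CC/C=C(\C)Cc1cc(C)co1 | intermediate
23 | (3R,6E)-1-(2,4-dihydroxyphenyl)-3-ethenyl-3,7-dimethyl-8-(4-methylfuran-2-yl)oct-6-en-1-one | C=C[C@](C)(CC/C=C(\C)Cc1cc(C)co1)CC(=O)c1ccc(O)cc1O | target

**Step count and risks**

Total steps: 15. Longest linear sequence: 13 (steps 1–4, 6–11, 13–15); steps 5 and 12 are side branches.

Steps most likely to fail:

Step 4. Ozone may not discriminate well enough: over-oxidation would also cleave the vinyl group, while stopping early leaves enol ether. The fallback sets out from 5 and returns at 8. Compound 5 would be oxidised with mCPBA (NaHCO3, CH2Cl2, 0 °C; Rubottom oxidation, which touches only the electron-rich enol ether) to (4R)-4-ethenyl-4-methyl-2-(triisopropylsilyloxy)cyclohexan-1-one F1. Desilylation with aq. HF in MeCN gives (4R)-4-ethenyl-2-hydroxy-4-methylcyclohexan-1-one F2. Cleavage of the α-hydroxy ketone with NaIO4 in aqueous THF turns the carbinol carbon into the aldehyde and the ketone carbon into the acid, which is 8.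

Step 6. The Grignard reagent may act as a base on the aldehyde, or be held back by the poorly soluble magnesium carboxylate, so that addition stalls. The fallback sets out from 8 and returns at 13. Compound 8 would be esterified with Me3SiCHN2 (toluene/MeOH, 0 °C) to methyl (4R)-4-methyl-4-(2-oxoethyl)hex-5-enoate F3. Reagent 11 (1.1 equiv, −78 °C) then adds to the aldehyde alone and gives methyl (4R)-4-{2-[2,4-bis(prop-2-en-1-yloxy)phenyl]-2-hydroxyethyl}-4-methylhex-5-enoate F4. LiAlH4 reduction of the ester gives diol 13.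

Step 13. The copper acetylide may attack with allylic transposition at the trisubstituted alkene carbon, or the diol may be O-alkylated, giving inseparable isomers. The fallback sets out from 19 and 17 and returns at 20. Diol 19 would be protected (2,2-dimethoxypropane, PPTS) as 4-ethynyl-2,2,4-trimethyl-1,3-dioxolane F5. Stannylation (n-BuLi, THF, −78 °C; Bu3SnCl) gives tributyl[(2,2,4-trimethyl-1,3-dioxolan-4-yl)ethynyl]stannane F6. Stille coupling of F6 with 17 (Pd2(dba)3, AsPh3, THF, 50 °C) proceeds through an η3-allyl complex of divalent palladium that delivers the alkynyl group to the CH2 terminus, giving (3R,6E)-1-[2,4-bis(prop-2-en-1-yloxy)phenyl]-3-ethenyl-3,7-dimethyl-10-(2,2,4-trimethyl-1,3-dioxolan-4-yl)dec-6-en-9-yn-1-one F7. Aqueous AcOH then frees diol 20.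

Further compounds
F1 | step 4 | (4R)-4-ethenyl-4-methyl-2-(triisopropylsilyloxy)cyclohexan-1-one (C2 epimers) | C=C[C@]1(C)CCC(=O)C(O[Si](C(C)C)(C(C)C)C(C)C)C1
F2 | step 4 | (4R)-4-ethenyl-2-hydroxy-4-methylcyclohexan-1-one (C2 epimers) | C=C[C@]1(C)CCC(=O)C(O)C1
F3 | step 6 | methyl (4R)-4-methyl-4-(2-oxoethyl)hex-5-enoate | C=C[C@@](C)(CC=O)CCC(=O)OC
F4 | step 6 | methyl (4R)-4-{2-[2,4-bis(prop-2-en-1-yloxy)phenyl]-2-hydroxyethyl}-4-methylhex-5-enoate (carbinol epimers) | C=C[C@@](C)(CC(O)c1ccc(OCC=C)cc1OCC=C)CCC(=O)OC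
F5 | step 13 | 4-ethynyl-2,2,4-trimethyl-1,3-dioxolane (racemic) | C#CC1(C)COC(C)(C)O1
F6 | step 13 | tributyl[(2,2,4-trimethyl-1,3-dioxolan-4-yl)ethynyl]stannane | CCCC[Sn](CCCC)(CCCC)C#CC1(C)COC(C)(C)O1
F7 | step 13 | (3R,6E)-1-[2,4-bis(prop-2-en-1-yloxy)phenyl]-3-ethenyl-3,7-dimethyl-10-(2,2,4-trimethyl-1,3-dioxolan-4-yl)dec-6-en-9-yn-1-one | C=C[C@@](C)(CC(=O)c1ccc(OCC=C)cc1OCC=C)CC/C=C(\C)CC#CC1(C)COC(C)(C)O1
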